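The pyran ring is formed by disconnecting its O1–C2 bond. The precursor is an ortho-(2,3-epoxygeranyl)phenol whose trans epoxide, a temporary ring spanning C2 and C3, comes from Sharpless epoxidation of geraniol. The key step exploits that C2 is the fully substituted pyran carbon, flanked by C3, which best carries positive charge: under acid the phenol oxygen O1 opens the epoxide 6-endo at C2 with inversion, so one operation closes the pyran ring and fixes the (S) quaternary centre. The C3 hydroxyl left behind is then eliminated to the C3=C4 alkene. The side-chain carbinol derives from the enantiomeric epoxide of the same alcohol, attached by alkyne–allyl coupling and trans reduction.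

Key step: step 6

Remark: ring atoms are numbered as in 2H-chromene (O1, C2, C3, C4, C4a, C5 to C8, C8a); because 2H-chromenes can reopen at O1–C2 on irradiation, all chromene intermediates are handled in the dark and below 80 °C.

Step 1
Reactants: 1 2-methylbenzene-1,4-diol (methylhydroquinone)
Product: 2 2-methyl-4-[(triisopropylsilyl)oxy]phenol
Conditions: i-Pr3SiCl (1.0 equiv), imidazole, DMF, 0 °C
Reagents that add atoms: chlorotriisopropylsilane, CC(C)[Si](Cl)(C(C)C)C(C)C
Why: Silyl ether formation, in which the bulky chlorosilane should react at the hydroxyl flanked by two ring hydrogens in preference to the one ortho to the methyl group, the regioisomer and the bis-ether being removed by chromatography.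

Step 2
Reactants: 2 2-methyl-4-[(triisopropylsilyl)oxy]phenol
Product: 3 2-bromo-6-methyl-4-[(triisopropylsilyl)oxy]phenol
Conditions: NBS (1.0 equiv), i-Pr2NH (10 mol%), CH2Cl2, −20 °C
Reagents that add atoms: N-bromosuccinimide, O=C1CCC(=O)N1Br
Why: Electrophilic aromatic bromination directed by the free hydroxyl to its only open ortho position, the para position being blocked and the positions beside the bulky silyl ether shielded.

Step 3
Reactants: 4 geraniol, (2E)-3,7-dimethylocta-2,6-dien-1-ol
Product: 5 (2R,3R)-2,3-epoxygeraniol, [(2R,3R)-3-methyl-3-(4-methylpent-3-en-1-yl)oxiran-2-yl]methanol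
Conditions: Ti(OiPr)4 (5 mol%), D-(−)-diethyl tartrate (6 mol%), t-BuOOH, 4 Å molecular sieves, CH2Cl2, −20 °C
Reagents that add atoms: tert-butyl hydroperoxide, CC(C)(C)OO
Why: Sharpless asymmetric epoxidation, in which the allylic hydroxyl binds the titanium tartrate so that only the allylic alkene is oxidised and the D-tartrate ligand dictates the face of oxygen delivery, setting both epoxide carbons as (R) with the trans relationship inherited from the (E)-alkene.

Step 4
Reactants: 5 (2R,3R)-2,3-epoxygeraniol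
Product: 6 [(2R,3R)-3-methyl-3-(4-methylpent-3-en-1-yl)oxiran-2-yl]methyl 4-methylbenzenesulfonate
Conditions: TsCl, Et3N, DMAP (5 mol%), CH2Cl2, 0 °C
Reagents that add atoms: 4-methylbenzenesulfonyl chloride, Cc1ccc(cc1)S(Cl)(=O)=O
Why: Sulfonylation of the primary alcohol, which turns the CH2 carbon into an electrophile without touching either stereocentre.

Step 5
Reactants: 3 2-bromo-6-methyl-4-[(triisopropylsilyl)oxy]phenol; 6 [(2R,3R)-3-methyl-3-(4-methylpent-3-en-1-yl)oxiran-2-yl]methyl 4-methylbenzenesulfonate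
Product: 8 2-methyl-6-{[(2R,3R)-3-methyl-3-(4-methylpent-3-en-1-yl)oxiran-2-yl]methyl}-4-[(triisopropylsilyl)oxy]phenol, via dilithio phenoxide 7 (not isolated)
Conditions: t-BuLi (3.1 equiv), THF, −78 °C; CuBr·SMe2 (10 mol%), then the tosylate, −78 → −20 °C; cold aq. NH4Cl; product used without chromatography on silica
Reagents that add atoms: none
Why: Deprotonation and bromine–lithium exchange give the C,O-dianion, whose aryl carbon should displace the primary tosylate under copper catalysis (sp2–sp3 cross-coupling) faster than it opens the hindered trisubstituted epoxide, so that both epoxide stereocentres pass through unchanged.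

Step 6
Reactants: 8 2-methyl-6-{[(2R,3R)-3-methyl-3-(4-methylpent-3-en-1-yl)oxiran-2-yl]methyl}-4-[(triisopropylsilyl)oxy]phenol
Product: 9 (2S,3R)-2,8-dimethyl-2-(4-methylpent-3-en-1-yl)-6-[(triisopropylsilyl)oxy]-3,4-dihydro-2H-chromen-3-ol
Conditions: camphor-10-sulfonic acid (10 mol%), CH2Cl2, −40 → 0 °C; Et3N quench
Reagents that add atoms: none
Why: The sulfonic acid activates the epoxide oxygen, positive charge builds on the methyl-bearing tertiary carbon C2 as its C–O bond lengthens, and the phenol oxygen O1 attacks C2 from the face opposite the departing oxygen, so that bond breaking and bond making stay coupled (borderline SN2, anti opening). The closest known reaction type is the acid-catalysed endo-selective opening of trisubstituted epoxides by a tethered hydroxyl, as used for tetrahydropyrans and for 2,2-dialkylchroman-3-ols from ortho-(2,3-epoxyalkyl)phenols. The pyran ring is closed in the 6-endo-tet mode by the new O1–C2 bond. C2 becomes (S) by inversion of the (R) epoxide carbon fixed by the tartrate ligand in step 3, and C3 keeps its C–O bond and therefore its (R) configuration. The step needs 6-endo over 5-exo attack and inversion rather than a free cation; the substrate secures the first through the tertiary versus secondary character of the two epoxide carbons and the second through the phenol held in a six-membered array anti to the breaking bond, supported by catalytic acid, a non-nucleophilic solvent and low temperature. The distant trisubstituted alkene cannot reach the epoxide and the aryl silyl ether is stable to the acid.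

Step 7
Reactants: 9 (2S,3R)-2,8-dimethyl-2-(4-methylpent-3-en-1-yl)-6-[(triisopropylsilyl)oxy]-3,4-dihydro-2H-chromen-3-ol
Product: 10 (2S)-2,8-dimethyl-2-(4-methylpent-3-en-1-yl)-6-[(triisopropylsilyl)oxy]-2H-chromene
Conditions: Burgess reagent (MeO2CNSO2NEt3 inner salt, 1.5 equiv), toluene, 70 °C
Reagents that add atoms: none
Why: Burgess dehydration, a thermal syn-elimination of the activated C3 hydroxyl together with a benzylic C4 hydrogen, the only β-hydrogens present because C2 is fully substituted, which should give the C3=C4 alkene and leave C2 untouched.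

Step 8
Reactants: 10 (2S)-2,8-dimethyl-2-(4-methylpent-3-en-1-yl)-6-[(triisopropylsilyl)oxy]-2H-chromene
Product: 11 (2E)-5-{(2S)-2,8-dimethyl-6-[(triisopropylsilyl)oxy]-2H-chromen-2-yl}-2-methylpent-2-en-1-ol
Conditions: SeO2 (0.3 equiv), t-BuOOH, salicylic acid (10 mol%), CH2Cl2, 0 °C → rt, stopped before full conversion
Reagents that add atoms: selenium dioxide, O=[Se]=O (oxygen carrier); tert-butyl hydroperoxide, CC(C)(C)OO (terminal oxidant)
Why: Selenium dioxide allylic oxidation (ene reaction followed by [2,3]-sigmatropic shift), which attacks the (E)-methyl group of a 2-methylalk-2-ene terminus and should therefore give the (E)-allylic alcohol, the chromene alkene having no allylic hydrogen.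

Step 9
Reactants: 11 (2E)-5-{(2S)-2,8-dimethyl-6-[(triisopropylsilyl)oxy]-2H-chromen-2-yl}-2-methylpent-2-en-1-ol
Product: 12 (2S)-2-[(3E)-5-bromo-4-methylpent-3-en-1-yl]-2,8-dimethyl-6-[(triisopropylsilyl)oxy]-2H-chromene
Conditions: CBr4, PPh3, 2,6-lutidine, CH2Cl2, −20 °C
Reagents that add atoms: tetrabromomethane, BrC(Br)(Br)Br
Why: Appel reaction, an SN2 displacement of the activated hydroxyl at the primary carbon that keeps the (E)-alkene in place.

Step 10
Reactants: 4 geraniol
Product: 13 (2S,3S)-2,3-epoxygeraniol, [(2S,3S)-3-methyl-3-(4-methylpent-3-en-1-yl)oxiran-2-yl]methanol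
Conditions: Ti(OiPr)4 (5 mol%), L-(+)-diethyl tartrate (6 mol%), t-BuOOH, 4 Å molecular sieves, CH2Cl2, −20 °C
Reagents that add atoms: tert-butyl hydroperoxide, CC(C)(C)OO
Why: Sharpless asymmetric epoxidation with the enantiomeric ligand, which sets the (S) configuration at the methyl-bearing carbon that becomes the side-chain carbinol.

Step 11
Reactants: 13 (2S,3S)-2,3-epoxygeraniol
Product: 14 (2S,3R)-3-(chloromethyl)-2-methyl-2-(4-methylpent-3-en-1-yl)oxirane
Conditions: PPh3, CCl4, NaHCO3, reflux
Reagents that add atoms: tetrachloromethane, ClC(Cl)(Cl)Cl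
Why: Appel chlorination of the primary alcohol under buffered conditions that leave the epoxide intact, the descriptor at the CH carbon changing only because chlorine raises the priority of the CH2 group.

Step 12
Reactants: 14 (2S,3R)-3-(chloromethyl)-2-methyl-2-(4-methylpent-3-en-1-yl)oxirane
Product: 15 (3S)-3,7-dimethyloct-6-en-1-yn-3-ol
Conditions: n-BuLi (3.2 equiv), THF, −40 → 0 °C; aq. NH4Cl
Reagents that add atoms: none
Why: Base-induced fragmentation of a 2,3-epoxy chloride, in which lithiation next to chlorine opens the epoxide by β-elimination and further base removes HCl to unveil the terminal alkyne, the tertiary C–O bond never being broken so that the carbinol keeps the (S) configuration.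

Step 13
Reactants: 12 (2S)-2-[(3E)-5-bromo-4-methylpent-3-en-1-yl]-2,8-dimethyl-6-[(triisopropylsilyl)oxy]-2H-chromene; 15 (3S)-3,7-dimethyloct-6-en-1-yn-3-ol
Product: 16 (3E,8S)-1-{(2S)-2,8-dimethyl-6-[(triisopropylsilyl)oxy]-2H-chromen-2-yl}-4,8,12-trimethyltrideca-3,11-dien-6-yn-8-ol
Conditions: CuI (10 mol%), K2CO3, Bu4NCl, DMF, rt
Reagents that add atoms: none
Why: Copper-catalysed alkynylation of an allylic halide, in which the terminal alkyne carbon should attack the unhindered primary carbon (SN2) rather than the substituted γ-carbon, retaining the (E)-trisubstituted alkene and leaving the tertiary hydroxyl and both stereocentres untouched.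

Step 14
Reactants: 16 (3E,8S)-1-{(2S)-2,8-dimethyl-6-[(triisopropylsilyl)oxy]-2H-chromen-2-yl}-4,8,12-trimethyltrideca-3,11-dien-6-yn-8-ol
Product: 17 (3E,6E,8S)-1-{(2S)-2,8-dimethyl-6-[(triisopropylsilyl)oxy]-2H-chromen-2-yl}-4,8,12-trimethyltrideca-3,6,11-trien-8-ol
Conditions: NaAlH2(OCH2CH2OMe)2 (3 equiv), THF, 0 °C → rt; aq. potassium sodium tartrate
Reagents that add atoms: none
Why: Hydroxyl-directed trans-hydroalumination of the propargylic alcohol, with hydride delivered from the alkoxyaluminate and protonolysis on work-up, which should give only the (E)-alkene while the isolated alkenes, the chromene and the aryl silyl ether are inert.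

Step 15
Reactants: 17 (3E,6E,8S)-1-{(2S)-2,8-dimethyl-6-[(triisopropylsilyl)oxy]-2H-chromen-2-yl}-4,8,12-trimethyltrideca-3,6,11-trien-8-ol
Product: 18 (2S)-2-[(3E,6E,8S)-8-hydroxy-4,8,12-trimethyltrideca-3,6,11-trien-1-yl]-2,8-dimethyl-2H-chromen-6-ol (CNP0155965.1)
Conditions: Bu4NF (1.1 equiv), THF, 0 °C; aq. NH4Cl
Reagents that add atoms: none
Why: Fluoride-induced cleavage of the aryl silyl ether under mild conditions that the tertiary allylic alcohol, the skipped diene and the chromene should tolerate.

Compound list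
1 | 2-methylbenzene-1,4-diol (methylhydroquinone) | Cc1cc(O)ccc1O | starting material
2 | 2-methyl-4-[(triisopropylsilyl)oxy]phenol | Cc1cc(O[Si](C(C)C)(C(C)C)C(C)C)ccc1O | intermediate
3 | 2-bromo-6-methyl-4-[(triisopropylsilyl)oxy]phenol | Cc1cc(O[Si](C(C)C)(C(C)C)C(C)C)cc(Br)c1O | intermediate
4 | geraniol, (2E)-3,7-dimethylocta-2,6-dien-1-ol | CC(C)=CCC/C(C)=C/CO | starting material
5 | (2R,3R)-2,3-epoxygeraniol, [(2R,3R)-3-methyl-3-(4-methylpent-3-en-1-yl)oxiran-2-yl]methanol | CC(C)=CCC[C@@]1(C)O[C@@H]1CO | intermediate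
6 | [(2R,3R)-3-methyl-3-(4-methylpent-3-en-1-yl)oxiran-2-yl]methyl 4-methylbenzenesulfonate | CC(C)=CCC[C@@]1(C)O[C@@H]1COS(=O)(=O)c2ccc(C)cc2 | intermediate
7 | lithium 2-lithio-6-methyl-4-[(triisopropylsilyl)oxy]phenoxide (dilithio phenoxide) | [Li]Oc1c(C)cc(O[Si](C(C)C)(C(C)C)C(C)C)cc1[Li] | intermediate
8 | 2-methyl-6-{[(2R,3R)-3-methyl-3-(4-methylpent-3-en-1-yl)oxiran-2-yl]methyl}-4-[(triisopropylsilyl)oxy]phenol | CC(C)=CCC[C@@]1(C)O[C@@H]1Cc2cc(O[Si](C(C)C)(C(C)C)C(C)C)cc(C)c2O | intermediate
9 | (2S,3R)-2,8-dimethyl-2-(4-methylpent-3-en-1-yl)-6-[(triisopropylsilyl)oxy]-3,4-dihydro-2H-chromen-3-ol | CC(C)=CCC[C@@]1(C)[C@H](O)Cc2cc(O[Si](C(C)C)(C(C)C)C(C)C)cc(C)c2O1 | intermediate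
10 | (2S)-2,8-dimethyl-2-(4-methylpent-3-en-1-yl)-6-[(triisopropylsilyl)oxy]-2H-chromene | CC(C)=CCC[C@@]1(C)C=Cc2cc(O[Si](C(C)C)(C(C)C)C(C)C)cc(C)c2O1 | intermediate
11 | (2E)-5-{(2S)-2,8-dimethyl-6-[(triisopropylsilyl)oxy]-2H-chromen-2-yl}-2-methylpent-2-en-1-ol | OC/C(C)=C/CC[C@@]1(C)C=Cc2cc(O[Si](C(C)C)(C(C)C)C(C)C)cc(C)c2O1 | intermediate
12 | (2S)-2-[(3E)-5-bromo-4-methylpent-3-en-1-yl]-2,8-dimethyl-6-[(triisopropylsilyl)oxy]-2H-chromene | BrC/C(C)=C/CC[C@@]1(C)C=Cc2cc(O[Si](C(C)C)(C(C)C)C(C)C)cc(C)c2O1 | intermediate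
13 | (2S,3S)-2,3-epoxygeraniol, [(2S,3S)-3-methyl-3-(4-methylpent-3-en-1-yl)oxiran-2-yl]methanol | CC(C)=CCC[C@]1(C)O[C@H]1CO | intermediate
14 | (2S,3R)-3-(chloromethyl)-2-methyl-2-(4-methylpent-3-en-1-yl)oxirane | CC(C)=CCC[C@]1(C)O[C@H]1CCl | intermediate
15 | (3S)-3,7-dimethyloct-6-en-1-yn-3-ol | CC(C)=CCC[C@](C)(O)C#C | intermediate
16 | (3E,8S)-1-{(2S)-2,8-dimethyl-6-[(triisopropylsilyl)oxy]-2H-chromen-2-yl}-4,8,12-trimethyltrideca-3,11-dien-6-yn-8-ol | CC(C)=CCC[C@](C)(O)C#CC/C(C)=C/CC[C@@]1(C)C=Cc2cc(O[Si](C(C)C)(C(C)C)C(C)C)cc(C)c2O1 | intermediate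
17 | (3E,6E,8S)-1-{(2S)-2,8-dimethyl-6-[(triisopropylsilyl)oxy]-2H-chromen-2-yl}-4,8,12-trimethyltrideca-3,6,11-trien-8-ol | CC(C)=CCC[C@](C)(O)/C=C/C/C(C)=C/CC[C@@]1(C)C=Cc2cc(O[Si](C(C)C)(C(C)C)C(C)C)cc(C)c2O1 | intermediate
18 | (2S)-2-[(3E,6E,8S)-8-hydroxy-4,8,12-trimethyltrideca-3,6,11-trien-1-yl]-2,8-dimethyl-2H-chromen-6-ol | CC(C)=CCC[C@](C)(O)/C=C/C/C(C)=C/CC[C@@]1(C)C=Cc2cc(O)cc(C)c2O1 | target

Total steps: 15. Longest linear sequence: 10 steps (steps 3 to 9 and 13 to 15 from geraniol 4; equally steps 1, 2, 5 to 9 and 13 to 15 from 1).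

Steps most likely to fail

Step 6. The phenol may attack the secondary epoxide carbon C3 (5-exo closure to a dihydrobenzofuran carbinol), or C–O cleavage at C2 may run ahead of O1–C2 bond formation so that configuration at C2 is partly lost. The fallback closes the same bond by axis-to-centre chirality transfer instead of epoxide opening; it sets out from 5 (with dianion 7 made from 3 as in step 5) and comes back to the route at 10, bypassing 8 and 9. Epoxy alcohol 5 would be chlorinated (PPh3, CCl4, NaHCO3) to (2R,3S)-3-(chloromethyl)-2-methyl-2-(4-methylpent-3-en-1-yl)oxirane F1, fragmented with n-BuLi to (3R)-3,7-dimethyloct-6-en-1-yn-3-ol F2 and acetylated (Ac2O, DMAP, Et3N) to (3R)-3,7-dimethyloct-6-en-1-yn-3-yl acetate F3. Dianion 7, transmetallated with CuBr·SMe2 and LiBr, should displace the acetate in an anti SN2′ reaction to give the axially chiral allene 2-[(Sa)-3,7-dimethylocta-1,2,6-trien-1-yl]-6-methyl-4-[(triisopropylsilyl)oxy]phenol F4. AgNO3 (10 mol%, acetone, rt) would then activate the distal allene π bond, and O1 adds anti at the dialkyl-substituted terminus (6-endo), which should deliver 10 directly with the (S) centre and the C3=C4 alkene in place.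

Step 5. The aryllithium may attack the sulfonyl sulfur or the epoxide, or the lithium phenoxide may close prematurely onto C3 before work-up. The fallback masks the phenol and uses a softer nucleophile; it sets out from 3 and 6 and comes back at 8. Phenol 3 would be O-allylated (allyl bromide, K2CO3, acetone) to 2-(allyloxy)-1-bromo-3-methyl-5-[(triisopropylsilyl)oxy]benzene F5. Bromine–lithium exchange (t-BuLi, Et2O, −78 °C) and conversion to the diaryl cuprate (CuI, 0.5 equiv) would be followed by alkylation with tosylate 6 to give (2R,3R)-3-{[2-(allyloxy)-3-methyl-5-(triisopropylsilyloxy)phenyl]methyl}-2-methyl-2-(4-methylpent-3-en-1-yl)oxirane F6. Pd(PPh3)4 with morpholine in THF would remove the allyl group under neutral conditions and return 8.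

Step 7. Activation of the hindered C3 hydroxyl next to the quaternary C2 may end in carbamate formation or in ring contraction through participation of the ring oxygen instead of syn-elimination. The fallback introduces the alkene through the ketone; it sets out from 9 and comes back at 10. Alcohol 9 would be oxidised (Dess–Martin periodinane, NaHCO3, CH2Cl2) to (2S)-2,8-dimethyl-2-(4-methylpent-3-en-1-yl)-6-[(triisopropylsilyl)oxy]-2H-chromen-3(4H)-one F7, which cannot epimerise because C2 carries no hydrogen. Enolisation toward C4, the only side with hydrogens (KN(SiMe3)2, PhNTf2, THF, −78 °C), would give (2S)-2,8-dimethyl-2-(4-methylpent-3-en-1-yl)-6-[(triisopropylsilyl)oxy]-2H-chromen-3-yl trifluoromethanesulfonate F8, and reduction of the triflate (Pd(OAc)2, PPh3, Bu3N, HCO2H, DMF, 60 °C) should give 10.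

Further compounds
F1 | step 6 | (2R,3S)-3-(chloromethyl)-2-methyl-2-(4-methylpent-3-en-1-yl)oxirane | CC(C)=CCC[C@@]1(C)O[C@@H]1CCl
F2 | step 6 | (3R)-3,7-dimethyloct-6-en-1-yn-3-ol | CC(C)=CCC[C@@](C)(O)C#C
F3 | step 6 | (3R)-3,7-dimethyloct-6-en-1-yn-3-yl acetate | CC(C)=CCC[C@@](C)(OC(C)=O)C#C
F4 | step 6 | 2-[(Sa)-3,7-dimethylocta-1,2,6-trien-1-yl]-6-methyl-4-[(triisopropylsilyl)oxy]phenol | CC(C)=CCCC(C)=[C@@]=C([H])c1cc(O[Si](C(C)C)(C(C)C)C(C)C)cc(C)c1O
F5 | step 5 | 2-(allyloxy)-1-bromo-3-methyl-5-[(triisopropylsilyl)oxy]benzene | C=CCOc1c(C)cc(O[Si](C(C)C)(C(C)C)C(C)C)cc1Br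
F6 | step 5 | (2R,3R)-3-{[2-(allyloxy)-3-methyl-5-(triisopropylsilyloxy)phenyl]methyl}-2-methyl-2-(4-methylpent-3-en-1-yl)oxirane | CC(C)=CCC[C@@]1(C)O[C@@H]1Cc2cc(O[Si](C(C)C)(C(C)C)C(C)C)cc(C)c2OCC=C
F7 | step 7 | (2S)-2,8-dimethyl-2-(4-methylpent-3-en-1-yl)-6-[(triisopropylsilyl)oxy]-2H-chromen-3(4H)-one | CC(C)=CCC[C@@]1(C)C(=O)Cc2cc(O[Si](C(C)C)(C(C)C)C(C)C)cc(C)c2O1
F8 | step 7 | (2S)-2,8-dimethyl-2-(4-methylpent-3-en-1-yl)-6-[(triisopropylsilyl)oxy]-2H-chromen-3-yl trifluoromethanesulfonate | CC(C)=CCC[C@@]1(C)C(OS(=O)(=O)C(F)(F)F)=Cc2cc(O[Si](C(C)C)(C(C)C)C(C)C)cc(C)c2O1
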